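If each partner met one starting material, the one-to-one case that I take as the zero of my scale, 20.0% of the partner charged in this recipe would be enough to clear the starting material.

in all of them: starting material 22 mM (fed, over 5.0 min)

| flask | partner | capture agent | remark | time |
|---|---|---|---|---|
| epsilon | 5 equiv | 1.1 mM | the very flask that is asked about, followed so far |  |
| gamma | 5 equiv | 2.2 mM | run made earlier |  |
| flask | 5.00 equiv | 1.10 mM |  | 5.0 d |

| run | time / d | starting material / % | isomer of the product / % |
|---|---|---|---|
| epsilon | 0.500 | 32.9 | 62.3 |
| epsilon | 1.04 | 31.6 | 63.6 |
| epsilon | 1.67 | 30.8 | 63.9 |
| epsilon | 2.08 | 30.9 | 63.8 |
| epsilon | 2.50 | 30.5 | 63.9 |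
| gamma | 0.417 | 33.4 | 58.5 |
| gamma | 1.25 | 30.6 | 58.9 |
| gamma | 2.50 | 30.3 | 58.6 |
| gamma | 4.00 | 30.9 | 58.9 |
| gamma | 5.00 | 30.9 | 59.4 |

(standard deviation of a reading: 0.3 percentage points)

* at 5.0 d, what has stopped the reaction, if anything has (all of the starting material has reacted / the partner has run out first / forward and back rates have come level / it is still moving)
* part of the starting material gone at 5.0 d
* the isomer of the product standing at 5.0 d, as a percentage of the starting material charged

- the analysis behind the earlier runs scatters by 0.3 percentage points, standard deviation
- the reaction counts as stopped when no species that holds the starting material changes by six tenths of a point or more over the second half of the time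

The readings look contradictory: the epsilon and gamma runs stand still with starting material at 30.5% and 30.9% at their last readings, although partner was charged at 5 equiv. A plain balance between starting material and isomer keeps their ratio fixed, yet that ratio of isomer to starting material is 2.10 in the epsilon run and 1.92 in the gamma run. The two runs share their partner charge, so I reckon from that. Counting one partner per starting material gone, the mean of the last readings of the two runs says that 13.9% of the charged partner has met starting material. I call this share the partner yield φ, the conversion at standstill per equivalent charged, and it is less than the one-to-one mark of 20.0%. So I reckon that the partner has run out first, and in that case 86.1% of it has been spent some other way. The flask has the charge of the epsilon run, so φ gives it a conversion of 69.3%, and I take its isomer from the last epsilon reading, 63.9%.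

The forecast gives forward and back rates have come level, conversion 69.3% and isomer 63.9%, holding that “neither has run out”.

The flask gives the partner has run out first, conversion 69.3% and isomer 63.8%.

    open intermediate + capture agent → trapped intermediate (k = 0.450 /M/s)
    starting material + partner → open intermediate + released group (k = 0.00540 /M/s)
    open intermediate ⇌ isomer of the product (K = 180, k = 0.0190 /s)
    open intermediate ⇌ target (K = 0.420, k = 0.0390 /s)
    2 partner → homo dimer (k = 0.00750 /M/s)

In the flask at 0.00548 d, the path to homo dimer uses partner 8.6 times as fast as the path to open intermediate. By the end, partner, the limiting reagent, stands at 0% of its charge, less than the 31% of starting material. The released group in the flask, 15.2 mM, is 13.9% of the partner charged, beside φ of 13.9%. For a neighbour flask with 8.8 mM of starting material and the same equivalents of partner, φ gives a conversion of 69.3%, and that flask stands at 71.1%.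

The data were computed with constants of no real substance; scatter was added.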